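## Retrosynthetic overview
1. The succinimide is closed last. NH3 condenses onto the succinate half-ester / acyl-oxazolidinone of an Evans syn-aldol adduct (C12–C13 bond), which leads back to C12 aldehyde 21.
2. The 6β-OH and the CHO both come from keto ester 20 in one hydride step (α-face attack at C6). Keto ester 20 comes from 6α-alcohol 19.
3. Rings A and B form in one operation, ring A (C4–C5) first and ring B (C9–C10) second. This is an H-atom-initiated head-to-tail bicyclisation of the acyclic chloro-trienol allylsilane 18. Equatorial C2–Cl and C6–OH select the chair–chair fold, and loss of Me3Si+ gives the C8(17) methylene.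
4. Compound 18 comes from alkyne 13 by syn silylmethyl-cupration/iodination and Reformatsky–Negishi coupling. Alkyne 13 comes from enal 11 and an allenylboronate.
5. Enal 11 comes from (R)-epichlorohydrin, isopropenyl Grignard and acetylide (C2, then inverted to C–Cl), plus Me3Al and CH2O.

Assumption: the SMILES is taken as authoritative. In labdane numbering it reads 2α-Cl (2S), 5S, 6β-OH (6R), 9S, 10R, 12S, 13R. Labdane numbers are used for positions throughout.

## Route

Step 1
Reactants: 1 (R)-epichlorohydrin; 2 isopropenylmagnesium bromide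
Product: 3 (2R)-1-chloro-4-methylpent-4-en-2-ol
Conditions: CuI (10 mol %), THF, −40 → 0 °C; aq. work-up
Reagents that add atoms: none
Why: Cu(I)-catalysed Grignard opening of the epoxide (SN2 at the unsubstituted carbon) breaks no bond at the carbinol centre, so the configuration of 1 becomes that of future C2.

Step 2
Reactants: 3 (2R)-1-chloro-4-methylpent-4-en-2-ol; 4 lithium acetylide–ethylenediamine complex
Product: 6 (4R)-2-methylhept-1-en-6-yn-4-ol, via epoxide 5 (not isolated)
Conditions: 4 (3 equiv), DMSO, 0 °C → rt; aq. work-up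
Reagents that add atoms: none
Why: The first equivalent of acetylide closes the chlorohydrin to the terminal epoxide and the second opens it at CH2 (SN2 epoxide alkynylation), so the C–O stereocentre is never touched.

Step 3
Reactants: 6 (4R)-2-methylhept-1-en-6-yn-4-ol
Product: 7 (4S)-4-chloro-2-methylhept-1-en-6-yne
Conditions: PPh3, CCl4, CH2Cl2, 40 °C
Reagents that add atoms: carbon tetrachloride, ClC(Cl)(Cl)Cl
Why: In this Appel deoxychlorination chloride displaces the alkoxyphosphonium by SN2, which inverts C2 to the S C–Cl centre of the target under neutral conditions that spare the alkene and alkyne.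

Step 4
Reactants: 7 (4S)-4-chloro-2-methylhept-1-en-6-yne
Product: 10 (2E,5S)-5-chloro-3,7-dimethylocta-2,7-dien-1-ol, via alkenylalane 8 (not isolated), via lithium alanate 9 (not isolated)
Conditions: Me3Al, Cp2ZrCl2 (25 mol %), CH2Cl2, 0 °C → rt; n-BuLi, THF, −78 °C; (CH2O)n, → rt; aq. work-up
Reagents that add atoms: trimethylaluminium, C[Al](C)C; paraformaldehyde (as formaldehyde), C=O
Why: Negishi Zr-catalysed syn-carboalumination puts CH3 on the internal and Al on the terminal alkyne carbon, giving only the E C5=C10 alkene and leaving the 1,1-disubstituted alkene alone, and the alanate is hydroxymethylated with retention.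

Step 5
Reactants: 10 (2E,5S)-5-chloro-3,7-dimethylocta-2,7-dien-1-ol
Product: 11 (2E,5S)-5-chloro-3,7-dimethylocta-2,7-dienal
Conditions: MnO2, CH2Cl2, rt
Reagents that add atoms: none
Why: MnO2 allylic oxidation is neutral, so it causes neither E/Z scrambling nor vinylogous loss of HCl.

Step 6
Reactants: 11 (2E,5S)-5-chloro-3,7-dimethylocta-2,7-dienal; 12 allenylboronic acid pinacol ester
Product: 13 (4S,5E,8S)-8-chloro-6,10-dimethylundeca-5,10-dien-1-yn-4-ol
Conditions: (S)-TRIP phosphoric acid (10 mol %), 4 Å MS, toluene, −20 °C; aq. work-up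
Reagents that add atoms: none
Why: In this chiral-phosphoric-acid-catalysed carbonyl propargylation (closed SE2′ allenylboration transition state) the (S)-acid directs 1,2-attack to the Si face of the enal and sets C6 as S (the later equatorial 6α-OH) under catalyst control.

Step 7
Reactants: 13 (4S,5E,8S)-8-chloro-6,10-dimethylundeca-5,10-dien-1-yn-4-ol; 14 (trimethylsilyl)methylmagnesium chloride
Product: 16 (1Z,4S,5E,8S)-8-chloro-1-iodo-6,10-dimethyl-2-[(trimethylsilyl)methyl]undeca-1,5,10-trien-4-ol, via alkenylcopper 15 (not isolated)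
Conditions: 14 (2.3 equiv), CuI (1.2 equiv), Et2O–Me2S, −30 → 0 °C; I2, −40 °C; aq. work-up
Reagents that add atoms: iodine, II
Why: Normant syn-carbocupration of the terminal alkyne (on its magnesium alkoxide) places CH2SiMe3 on C8 and Cu on C9 cis to it, and iodinolysis with retention fixes the C8=C9 geometry (C9 substituent trans to C7) needed for an equatorial side chain.

Step 8
Reactants: 16 (1Z,4S,5E,8S)-8-chloro-1-iodo-6,10-dimethyl-2-[(trimethylsilyl)methyl]undeca-1,5,10-trien-4-ol; 17 (2-ethoxy-2-oxoethyl)zinc bromide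
Product: 18 ethyl (3Z,6S,7E,10S)-10-chloro-6-hydroxy-8,12-dimethyl-4-[(trimethylsilyl)methyl]trideca-3,7,12-trienoate
Conditions: 17 (3 equiv), Pd2(dba)3 (2.5 mol %), XPhos (6 mol %), THF, rt → 40 °C
Reagents that add atoms: none
Why: Negishi-type coupling of a Reformatsky reagent with an alkenyl iodide proceeds with retention of geometry, and the weakly basic zinc enolate does not conjugate the β,γ-unsaturated ester or touch the secondary chloride.

Step 9
Reactants: 18 ethyl (3Z,6S,7E,10S)-10-chloro-6-hydroxy-8,12-dimethyl-4-[(trimethylsilyl)methyl]trideca-3,7,12-trienoate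
Product: 19 ethyl 2-[(1S,4S,4aS,7S,8aR)-7-chloro-4-hydroxy-5,5,8a-trimethyl-2-methylidenedecahydronaphthalen-1-yl]acetate
Conditions: Co(II)(salen-tBu4) (5 mol %), 1-fluoro-2,4,6-trimethylpyridinium triflate (1.1 equiv), (Me2SiH)2O (1.1 equiv, slow addition), PhCF3 (0.01 M), 0 °C; aq. NaHCO3
Reagents that add atoms: none
Why: Proposed new method: a Co(III)–H formed in situ transfers H• only to the least hindered 1,1-disubstituted alkene (the neutral counterpart of the cyclase protonation) to give the tertiary C4 radical; two 6-endo closures (C4–C5, then C9–C10) follow through the chair–chair fold that keeps both C2–Cl and C6–OH equatorial (A1,3 strain with C20 holds H6 inside), which sets 5α-H, 10β-Me and the 9β side chain; the β-silyl C8 radical is then oxidised (radical–polar crossover) and loses Me3Si+ to give only the C8(17) methylene; the closest known reaction types are Co(salen)/N-fluoropyridinium/silane MHAT-initiated bicyclisations of free-hydroxy polyenes terminated by arenes and allylsilane-terminated cationic polyene cyclisations.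

Step 10
Reactants: 19 ethyl 2-[(1S,4S,4aS,7S,8aR)-7-chloro-4-hydroxy-5,5,8a-trimethyl-2-methylidenedecahydronaphthalen-1-yl]acetate
Product: 20 ethyl 2-[(1S,4aS,7S,8aR)-7-chloro-5,5,8a-trimethyl-2-methylidene-4-oxodecahydronaphthalen-1-yl]acetate
Conditions: Dess–Martin periodinane, CH2Cl2, 0 °C; cold NaHCO3/Na2S2O3 work-up
Reagents that add atoms: none
Why: Dess–Martin oxidation removes the equatorial 6α-carbinol, which has finished its work as a control element, under conditions mild enough to keep the β,γ-enone unconjugated and C5 trans-fused.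

Step 11
Reactants: 20 ethyl 2-[(1S,4aS,7S,8aR)-7-chloro-5,5,8a-trimethyl-2-methylidene-4-oxodecahydronaphthalen-1-yl]acetate
Product: 21 2-[(1S,4R,4aS,7S,8aR)-7-chloro-4-hydroxy-5,5,8a-trimethyl-2-methylidenedecahydronaphthalen-1-yl]acetaldehyde
Conditions: DIBAL-H (3 equiv), CH2Cl2, −78 °C; MeOH, then aq. Rochelle salt
Reagents that add atoms: none
Why: In this DIBAL reduction the β face of C6 is blocked by the syn-axial C10 and C4 methyls, so hydride arrives from the α face and sets the axial 6β-OH (6R), while the ester stops at the aluminium hemiacetal at −78 °C and gives the aldehyde on work-up.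

Step 12
Reactants: 22 (R)-4-benzyl-1,3-oxazolidin-2-one; 23 methyl 4-chloro-4-oxobutanoate
Product: 24 methyl 4-[(4R)-4-benzyl-2-oxo-1,3-oxazolidin-3-yl]-4-oxobutanoate
Conditions: n-BuLi, THF, −78 °C; then 23, → 0 °C
Reagents that add atoms: none
Why: N-acylation of the lithiated Evans auxiliary by the acid chloride is much faster than attack on the methyl ester, and the auxiliary centre is not involved.

Step 13
Reactants: 24 methyl 4-[(4R)-4-benzyl-2-oxo-1,3-oxazolidin-3-yl]-4-oxobutanoate; 21 2-[(1S,4R,4aS,7S,8aR)-7-chloro-4-hydroxy-5,5,8a-trimethyl-2-methylidenedecahydronaphthalen-1-yl]acetaldehyde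
Product: 26 methyl (3R,4S)-3-{[(4R)-4-benzyl-2-oxo-1,3-oxazolidin-3-yl]carbonyl}-5-[(1S,4R,4aS,7S,8aR)-7-chloro-4-hydroxy-5,5,8a-trimethyl-2-methylidenedecahydronaphthalen-1-yl]-4-hydroxypentanoate, via boron enolate 25 (not isolated)
Conditions: 24 (2 equiv), Bu2BOTf, Et3N, CH2Cl2, 0 °C; 21, −78 → 0 °C; pH 7 buffer, MeOH, H2O2
Reagents that add atoms: none
Why: In this Evans syn-aldol reaction the Z-boron enolate reacts through a Zimmerman–Traxler chair whose face is fixed by the (R)-benzyl group, giving 12S,13R under reagent control, and the hindered axial 6β-OH is left alone.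

Step 14
Reactants: 26 methyl (3R,4S)-3-{[(4R)-4-benzyl-2-oxo-1,3-oxazolidin-3-yl]carbonyl}-5-[(1S,4R,4aS,7S,8aR)-7-chloro-4-hydroxy-5,5,8a-trimethyl-2-methylidenedecahydronaphthalen-1-yl]-4-hydroxypentanoate
Product: 28 haterumaimide F, via hydroxy amide 27 (not isolated)
Conditions: NH3 (7 M in MeOH), 0 °C → rt
Reagents that add atoms: ammonia, N
Why: Ammonolysis of the C15 ester (directly or through its γ-lactone) gives the primary amide, whose nitrogen closes 5-exo onto the activated acyl-oxazolidinone and expels the auxiliary irreversibly (imide formation), under a base too weak for retro-aldol or C13 epimerisation.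

## Compound list
1 | (R)-epichlorohydrin | ClC[C@H]1CO1 | starting material
2 | isopropenylmagnesium bromide | C=C(C)[Mg]Br | starting material
3 | (2R)-1-chloro-4-methylpent-4-en-2-ol | C=C(C)C[C@@H](O)CCl | intermediate
4 | lithium acetylide–ethylenediamine complex | [Li]C#C.NCCN | starting material
5 | (2R)-2-(2-methylprop-2-enyl)oxirane (not isolated) | C=C(C)C[C@@H]1CO1 | intermediate
6 | (4R)-2-methylhept-1-en-6-yn-4-ol | C=C(C)C[C@@H](O)CC#C | intermediate
7 | (4S)-4-chloro-2-methylhept-1-en-6-yne | C=C(C)C[C@H](Cl)CC#C | intermediate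
8 | [(1E,4S)-4-chloro-2,6-dimethylhepta-1,6-dienyl]dimethylalane (not isolated) | C=C(C)C[C@H](Cl)C/C(C)=C/[Al](C)C | intermediate
9 | lithium butyl[(1E,4S)-4-chloro-2,6-dimethylhepta-1,6-dienyl]dimethylalanate (not isolated) | [Li+].C=C(C)C[C@H](Cl)C/C(C)=C/[Al-](C)(C)CCCC | intermediate
10 | (2E,5S)-5-chloro-3,7-dimethylocta-2,7-dien-1-ol | C=C(C)C[C@H](Cl)C/C(C)=C/CO | intermediate
11 | (2E,5S)-5-chloro-3,7-dimethylocta-2,7-dienal | C=C(C)C[C@H](Cl)C/C(C)=C/C=O | intermediate
12 | allenylboronic acid pinacol ester | C=C=CB1OC(C)(C)C(C)(C)O1 | starting material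
13 | (4S,5E,8S)-8-chloro-6,10-dimethylundeca-5,10-dien-1-yn-4-ol | C=C(C)C[C@H](Cl)C/C(C)=C/[C@@H](O)CC#C | intermediate
14 | (trimethylsilyl)methylmagnesium chloride | C[Si](C)(C)C[Mg]Cl | starting material
15 | (Z)-alkenylcopper of 13, as its chloromagnesium alkoxide (not isolated) | C=C(C)C[C@H](Cl)C/C(C)=C/[C@@H](O[Mg]Cl)C/C(C[Si](C)(C)C)=C/[Cu] | intermediate
16 | (1Z,4S,5E,8S)-8-chloro-1-iodo-6,10-dimethyl-2-[(trimethylsilyl)methyl]undeca-1,5,10-trien-4-ol | C=C(C)C[C@H](Cl)C/C(C)=C/[C@@H](O)C/C(C[Si](C)(C)C)=C/I | intermediate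
17 | (2-ethoxy-2-oxoethyl)zinc bromide | CCOC(=O)C[Zn]Br | starting material
18 | ethyl (3Z,6S,7E,10S)-10-chloro-6-hydroxy-8,12-dimethyl-4-[(trimethylsilyl)methyl]trideca-3,7,12-trienoate | C=C(C)C[C@H](Cl)C/C(C)=C/[C@@H](O)C/C(C[Si](C)(C)C)=C/CC(=O)OCC | intermediate
19 | ethyl 2-[(1S,4S,4aS,7S,8aR)-7-chloro-4-hydroxy-5,5,8a-trimethyl-2-methylidenedecahydronaphthalen-1-yl]acetate (2α-Cl, 6α-OH) | C=C1C[C@H](O)[C@H]2C(C)(C)C[C@H](Cl)C[C@]2(C)[C@H]1CC(=O)OCC | intermediate
20 | ethyl 2-[(1S,4aS,7S,8aR)-7-chloro-5,5,8a-trimethyl-2-methylidene-4-oxodecahydronaphthalen-1-yl]acetate | C=C1CC(=O)[C@H]2C(C)(C)C[C@H](Cl)C[C@]2(C)[C@H]1CC(=O)OCC | intermediate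
21 | 2-[(1S,4R,4aS,7S,8aR)-7-chloro-4-hydroxy-5,5,8a-trimethyl-2-methylidenedecahydronaphthalen-1-yl]acetaldehyde (6β-OH) | C=C1C[C@@H](O)[C@H]2C(C)(C)C[C@H](Cl)C[C@]2(C)[C@H]1CC=O | intermediate
22 | (R)-4-benzyl-1,3-oxazolidin-2-one | O=C1OC[C@@H](Cc2ccccc2)N1 | starting material
23 | methyl 4-chloro-4-oxobutanoate | COC(=O)CCC(=O)Cl | starting material
24 | methyl 4-[(4R)-4-benzyl-2-oxo-1,3-oxazolidin-3-yl]-4-oxobutanoate | COC(=O)CCC(=O)N1[C@H](Cc2ccccc2)COC1=O | intermediate
25 | (Z)-dibutylboron enolate of 24 (not isolated) | COC(=O)C/C=C(\OB(CCCC)CCCC)N1[C@H](Cc2ccccc2)COC1=O | intermediate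
26 | Evans syn-aldol adduct (12S,13R), methyl ester | C=C1C[C@@H](O)[C@H]2C(C)(C)C[C@H](Cl)C[C@]2(C)[C@H]1C[C@H](O)[C@@H](CC(=O)OC)C(=O)N1[C@H](Cc2ccccc2)COC1=O | intermediate
27 | C15 primary amide of 26 (not isolated) | C=C1C[C@@H](O)[C@H]2C(C)(C)C[C@H](Cl)C[C@]2(C)[C@H]1C[C@H](O)[C@@H](CC(N)=O)C(=O)N1[C@H](Cc2ccccc2)COC1=O | intermediate
28 | haterumaimide F, (3R)-3-{(1S)-2-[(1S,4R,4aS,7S,8aR)-7-chloro-4-hydroxy-5,5,8a-trimethyl-2-methylidenedecahydronaphthalen-1-yl]-1-hydroxyethyl}pyrrolidine-2,5-dione | C=C1C[C@@H](O)[C@H]2C(C)(C)C[C@H](Cl)C[C@]2(C)[C@H]1C[C@H](O)[C@H]1CC(=O)NC1=O | target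

## Step count and risks
Total steps: 14. Longest linear sequence: 13 (steps 1–11, 13, 14).

**Step 9 (bicyclisation).**
- The risks are fluoro- or protodesilylation of the allylsilane, arrest after ring A, and re-initiation at the new C8(17) methylene.
- The fallback sets out from 18 and returns at 19. It separates initiation from cyclisation and makes the cascade purely cationic.
- Co-catalysed Markovnikov hydrochlorination (TsCl as chlorine donor, PhSiH3, EtOH) of only the 1,1-disubstituted alkene gives the isolable tertiary chloride ethyl (3Z,6S,7E,10R)-10,12-dichloro-6-hydroxy-8,12-dimethyl-4-[(trimethylsilyl)methyl]trideca-3,7-dienoate F1.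
- The tertiary C–Cl alone is then abstracted with AgSbF6 and 2,6-di-tert-butyl-4-methylpyridine in CH2Cl2 at −78 °C. The discrete C4 cation undergoes the classical allylsilane-terminated bicyclisation with no acid, no oxidant and no hydride present, so 19 cannot react further.

**Step 7 (carbocupration on a free homopropargylic alcohol, then iodination of an allylsilane).**
- The risks are sluggish or misdirected addition and iododesilylation.
- The fallback sets out from 13 and returns at 18, bypassing 16. It reverses the polarity of the CH2SiMe3 unit.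
- Cu-catalysed syn borylcupration/alkylation (B2pin2, CuCl/Xantphos, NaOt-Bu, ICH2SiMe3) puts boron on C9 and the electrophilic CH2SiMe3 on C8. This gives (1Z,4S,5E,8S)-8-chloro-6,10-dimethyl-1-(4,4,5,5-tetramethyl-1,3,2-dioxaborolan-2-yl)-2-[(trimethylsilyl)methyl]undeca-1,5,10-trien-4-ol F2.
- F2 is joined to ethyl bromoacetate by Suzuki–Miyaura coupling (Pd(OAc)2, P(o-tol)3, K3PO4) to give 18.

**Step 4 (alanate chemistry next to a homopropargylic secondary chloride).**
- The risks are ring closure of the nucleophilic alanate 9 onto C2 to give a cyclobutene, and Lewis-acid ionisation of the chloride.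
- The fallback sets out from 7 and returns at 11, bypassing 9 and 10. It avoids any carbanionic alkenyl metal.
- The neutral alkenylalane 8 is quenched with I2 to give (1E,4S)-4-chloro-1-iodo-2,6-dimethylhepta-1,6-diene F3.
- F3 is formylated directly by Pd-catalysed reductive carbonylation (Pd(PPh3)4, CO 1 atm, slow addition of Bu3SnH, THF, 50 °C) with retention of geometry to give enal 11.

## Further compounds
F1 | step 9 | ethyl (3Z,6S,7E,10R)-10,12-dichloro-6-hydroxy-8,12-dimethyl-4-[(trimethylsilyl)methyl]trideca-3,7-dienoate | CC(C)(Cl)C[C@H](Cl)C/C(C)=C/[C@@H](O)C/C(C[Si](C)(C)C)=C/CC(=O)OCC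
F2 | step 7 | (1Z,4S,5E,8S)-8-chloro-6,10-dimethyl-1-(4,4,5,5-tetramethyl-1,3,2-dioxaborolan-2-yl)-2-[(trimethylsilyl)methyl]undeca-1,5,10-trien-4-ol | C=C(C)C[C@H](Cl)C/C(C)=C/[C@@H](O)C/C(C[Si](C)(C)C)=C/B1OC(C)(C)C(C)(C)O1
F3 | step 4 | (1E,4S)-4-chloro-1-iodo-2,6-dimethylhepta-1,6-diene | C=C(C)C[C@H](Cl)C/C(C)=C/I
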